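**Retrosynthetic overview**
1. The δ-lactone is the only ring and is made last, in the order of the presumed polyketide pathway. A linear 3,5,7,9,11-pentahydroxyicosanoyl thioester is off-loaded by its own 5-OH (C1–O bond). The 3-OH is then lost to give the ring-locked cis-enoate.
2. C2–C3: the last C2 unit comes from a malonic acid half thioester by decarboxylative aldol onto a C3 aldehyde, in the same flask as line 1.
3. C10–C11 and the C9 carbinol: 1,5-anti boron aldol of a C9 methyl ketone with decanal, with the boron aldolate reduced in situ (9,11-syn).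
4. C5/C7 anti-diol: two-directional iridium-catalysed double allylation of propane-1,3-diol. One Wacker oxidation tells the homotopic allyl ends apart (C9 ketone), and the other end stays as the masked C3 aldehyde.
5. Chain numbering: C1 = lactone carbonyl, C20 = terminal CH3. Target centres are C5 (S), C7 (S), C9 (R), C11 (R), which means 5,7-anti, 7,9-anti and 9,11-syn.

Assumption: (S)-Cl,MeO-BIPHEP is taken as the ligand enantiomer that gives (4S,6S)-3. If the rotation of 3 shows the opposite, the ligand enantiomers are exchanged throughout and nothing else changes.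

**Step 1**
Reactants: 1 propane-1,3-diol; 2 allyl acetate
Product: 3 (4S,6S)-nona-1,8-diene-4,6-diol
Conditions: 2 (10 equiv), [Ir(cod)Cl]2 (5 mol%), (S)-Cl,MeO-BIPHEP (10 mol%), 4-chloro-3-nitrobenzoic acid (20 mol%), Cs2CO3 (40 mol%), 1,4-dioxane, 90 °C
Reagents that add atoms: allyl acetate (2), C=CCOC(C)=O
Why: Krische-type transfer-hydrogenative carbonyl allylation run in both directions; each CH2OH is dehydrogenated to the aldehyde and allylated by the chiral pi-allyl iridium C,O-benzoate under catalyst control, and the second addition diverts the minor enantiomer into the syn diol (Horeau amplification), so C5 and C7 are both set S and anti in very high ee.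

**Step 2**
Reactants: 3 (4S,6S)-nona-1,8-diene-4,6-diol
Product: 4 (4S,6S)-2,2-dimethyl-4,6-di(prop-2-en-1-yl)-1,3-dioxane
Conditions: 2,2-dimethoxypropane (3 equiv), PPTS (5 mol%), CH2Cl2, 23 °C
Reagents that add atoms: 2,2-dimethoxypropane, COC(C)(C)OC
Why: Acid-catalysed transketalisation that touches no stereocentre; it makes the C7 oxygen the ether-type oxygen needed for the 1,5-induction in step 4, and the strained anti-acetonide falls off under the acid of step 7 without a separate deprotection.

**Step 3**
Reactants: 4 (4S,6S)-2,2-dimethyl-4,6-di(prop-2-en-1-yl)-1,3-dioxane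
Product: 5 1-[(4R,6S)-2,2-dimethyl-6-(prop-2-en-1-yl)-1,3-dioxan-4-yl]propan-2-one
Conditions: PdCl2 (10 mol%), Cu(OAc)2 (20 mol%), O2 (1 atm), N,N-dimethylacetamide/H2O 7:1, 23 °C, stopped at about 60% conversion, unreacted 4 recovered and recycled
Reagents that add atoms: water, O
Why: Tsuji–Wacker oxidation (Markovnikov hydroxypalladation, then beta-hydride elimination); the two allyl groups of C2-symmetric 4 are homotopic, so attack at either one gives the same ketone and only over-oxidation has to be limited by partial conversion, Cu(OAc)2 keeps the medium too weakly acidic to open the acetonide, and the change of the C7 descriptor to R is only a CIP priority change.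

**Step 4**
Reactants: 5 1-[(4R,6S)-2,2-dimethyl-6-(prop-2-en-1-yl)-1,3-dioxan-4-yl]propan-2-one; 6 decanal
Product: 9 (2R,4R)-1-[(4S,6S)-2,2-dimethyl-6-(prop-2-en-1-yl)-1,3-dioxan-4-yl]tridecane-2,4-diol, via dicyclohexylboron enolate 7 (not isolated), via dicyclohexylboron aldolate 8 (not isolated)
Conditions: Cy2BCl (1.4 equiv), Et3N (1.6 equiv), Et2O, 0 °C; 6 (1.3 equiv), −78 °C, 3 h; LiBH4 (2 M in THF, 4 equiv), −78 °C, 2 h; then MeOH, pH 7 buffer, 30% H2O2, 0 to 23 °C
Reagents that add atoms: decanal (6), CCCCCCCCCC=O; chlorodicyclohexylborane, ClB(C1CCCCC1)C1CCCCC1 (its boron group is present in 7 and 8 only)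
Why: Paterson-type 1,5-anti boron aldol of the kinetic methyl-side enolate sets C11 (R) anti to the C7 acetal oxygen through a boat transition state held by a formyl C–H···O contact to that oxygen, and external hydride delivery to the six-membered boron chelate 8 (Narasaka–Prasad-type reduction in situ) sets C9 (R) syn to C11 and therefore anti to C7.

**Step 5**
Reactants: 9 (2R,4R)-1-[(4S,6S)-2,2-dimethyl-6-(prop-2-en-1-yl)-1,3-dioxan-4-yl]tridecane-2,4-diol
Product: 10 2-[(4R,6S)-6-[(2R,4R)-2,4-dihydroxytridecyl]-2,2-dimethyl-1,3-dioxan-4-yl]acetaldehyde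
Conditions: O3, CH2Cl2, −78 °C; then PPh3 (1.2 equiv), −78 to 23 °C
Reagents that add atoms: ozone, [O-][O+]=O
Why: Ozonolysis with reductive work-up unmasks the C3 aldehyde under neutral conditions; the free 9,11-diol and the acetonide are inert, no small-ring lactol can form with the distant hydroxyls, and the C5 descriptor changes to R by CIP priority only.

**Step 6**
Reactants: 11 Meldrum's acid (2,2-dimethyl-1,3-dioxane-4,6-dione); 12 ethanethiol
Product: 13 3-(ethylsulfanyl)-3-oxopropanoic acid (S-ethyl malonic acid half thioester)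
Conditions: 12 (1.5 equiv), MeCN, sealed tube, 85 °C, 8 h
Reagents that add atoms: ethanethiol (12), CCS
Why: Thiolysis of Meldrum's acid (acyl substitution with ring opening and loss of acetone) gives the malonyl thioester extender unit in one operation from two bulk chemicals.

**Step 7**
Reactants: 10 2-[(4R,6S)-6-[(2R,4R)-2,4-dihydroxytridecyl]-2,2-dimethyl-1,3-dioxan-4-yl]acetaldehyde; 13 3-(ethylsulfanyl)-3-oxopropanoic acid
Product: 17 (6S)-6-[(2S,4R,6R)-2,4,6-trihydroxypentadecyl]-5,6-dihydro-2H-pyran-2-one (target), via acetonide beta-hydroxy thioester 14 (not isolated), via pentahydroxy thioester 15 (not isolated), via beta-hydroxy delta-lactone 16 (not isolated)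
Conditions: (a) 13 (1.8 equiv), copper bis(2-ethylhexanoate) (20 mol%), 5-methoxybenzimidazole (22 mol%), wet THF, air, 23 °C, 24 h; (b) TsOH·H2O (1.0 equiv), 40 °C, slow N2 sweep, 3 h; (c) toluene/1,4-dioxane 4:1 added to 0.01 M, THF and water distilled off (Dean–Stark), 95 °C, 3 h
Reagents that add atoms: 3-(ethylsulfanyl)-3-oxopropanoic acid (13), CCSC(=O)CC(=O)O
Why: Proposed new method: three known reaction types are run in one flask on an unprotected polyol in the order a polyketide synthase uses them; (a) the copper-bound half-thioester enolate adds to the aldehyde and CO2 leaves afterwards under neutral, wet, hydroxyl-tolerant conditions, giving a C3 epimer mixture that is irrelevant; (b) acid hydrolysis of the anti-acetonide frees the 5-OH, the only hydroxyl that reaches the thioester through a six-membered transition state (3-OH would give a beta-lactone, 7-OH an eight-membered ring), so the chain is released as the delta-lactone while EtSH (bp 35 °C) is swept out before any Michael acceptor exists; (c) acid-catalysed dehydration through the lactone enol removes only the 3-OH, the only hydroxyl beta to a carbonyl, and inside the ring the alkene can only be cis; the closest known reaction types are the decarboxylative thioester aldol, Masamune-type thioester lactonisation and the TsOH-promoted lactonisation–dehydration of 3,5-dihydroxy esters; none of the four stereocentres is touched, and the 5,7-anti relation disfavours oxa-Michael closure of the 7-OH to a 2,6-dioxabicyclo[3.3.1]nonan-3-one because the side chain would have to sit axial.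

**Compound list**
1 | propane-1,3-diol | OCCCO | starting material
2 | allyl acetate | C=CCOC(C)=O | starting material
3 | (4S,6S)-nona-1,8-diene-4,6-diol | C=CC[C@H](O)C[C@@H](O)CC=C | intermediate
4 | (4S,6S)-2,2-dimethyl-4,6-di(prop-2-en-1-yl)-1,3-dioxane | C=CC[C@H]1C[C@@H](OC(C)(C)O1)CC=C | intermediate
5 | 1-[(4R,6S)-2,2-dimethyl-6-(prop-2-en-1-yl)-1,3-dioxan-4-yl]propan-2-one | CC(=O)C[C@H]1C[C@@H](OC(C)(C)O1)CC=C | intermediate
6 | decanal | CCCCCCCCCC=O | starting material
7 | dicyclohexylboron enolate of 5 (methyl-side enolate, O-BCy2; dioxane centres 4R,6S) | C=C(OB(C1CCCCC1)C1CCCCC1)C[C@H]1C[C@@H](OC(C)(C)O1)CC=C | intermediate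
8 | dicyclohexylboron aldolate, (4R)-4-(dicyclohexylboryloxy)-1-[(4R,6S)-2,2-dimethyl-6-(prop-2-en-1-yl)-1,3-dioxan-4-yl]tridecan-2-one | CCCCCCCCC[C@@H](OB(C1CCCCC1)C1CCCCC1)CC(=O)C[C@H]1C[C@@H](OC(C)(C)O1)CC=C | intermediate
9 | (2R,4R)-1-[(4S,6S)-2,2-dimethyl-6-(prop-2-en-1-yl)-1,3-dioxan-4-yl]tridecane-2,4-diol | CCCCCCCCC[C@@H](O)C[C@@H](O)C[C@H]1C[C@@H](OC(C)(C)O1)CC=C | intermediate
10 | 2-[(4R,6S)-6-[(2R,4R)-2,4-dihydroxytridecyl]-2,2-dimethyl-1,3-dioxan-4-yl]acetaldehyde | CCCCCCCCC[C@@H](O)C[C@@H](O)C[C@H]1C[C@@H](OC(C)(C)O1)CC=O | intermediate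
11 | Meldrum's acid (2,2-dimethyl-1,3-dioxane-4,6-dione) | CC1(C)OC(=O)CC(=O)O1 | starting material
12 | ethanethiol | CCS | starting material
13 | 3-(ethylsulfanyl)-3-oxopropanoic acid | CCSC(=O)CC(=O)O | intermediate
14 | S-ethyl 4-[(4S,6S)-6-[(2R,4R)-2,4-dihydroxytridecyl]-2,2-dimethyl-1,3-dioxan-4-yl]-3-hydroxybutanethioate (C3 epimer mixture) | CCCCCCCCC[C@@H](O)C[C@@H](O)C[C@H]1C[C@@H](OC(C)(C)O1)CC(O)CC(=O)SCC | intermediate
15 | S-ethyl (5R,7S,9R,11R)-3,5,7,9,11-pentahydroxyicosanethioate (C3 epimer mixture) | CCCCCCCCC[C@@H](O)C[C@@H](O)C[C@H](O)C[C@@H](O)CC(O)CC(=O)SCC | intermediate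
16 | (6R)-4-hydroxy-6-[(2S,4R,6R)-2,4,6-trihydroxypentadecyl]oxan-2-one (C4 epimer mixture) | CCCCCCCCC[C@@H](O)C[C@@H](O)C[C@H](O)C[C@@H]1CC(O)CC(=O)O1 | intermediate
17 | (6S)-6-[(2S,4R,6R)-2,4,6-trihydroxypentadecyl]-5,6-dihydro-2H-pyran-2-one | CCCCCCCCC[C@@H](O)C[C@@H](O)C[C@H](O)C[C@@H]1CC=CC(=O)O1 | target

**Total step count:** 7. **Longest linear sequence:** 6 (steps 1, 2, 3, 4, 5, 7).

**Three steps most likely to fail**

Step 7. The risks are slow or incomplete dehydration of 16, re-addition of thiol, and acetonide migration to the 9,11-diol. The fallback runs from 10 back to 17. It installs the cis-alkene before the ring, so no dehydration is needed. Still–Gennari olefination of 10 with methyl bis(2,2,2-trifluoroethyl)phosphonoacetate (KN(SiMe3)2, 18-crown-6, THF, −78 °C) gives methyl (2Z)-4-[(4S,6S)-6-[(2R,4R)-2,4-dihydroxytridecyl]-2,2-dimethyl-1,3-dioxan-4-yl]but-2-enoate F1. TsOH·H2O in aqueous MeOH at 40 °C then removes the acetonide. The freed 5-OH closes onto the cis-enoate and gives 17 directly.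

Step 4. The risk is that 1,5-induction from an acetonide oxygen in a twist-boat dioxane is weaker than from a benzyl-type ether, which would leave a C11 epimer that carries through the reduction. The fallback runs from 4 back to 9. It moves the bond made from C10–C11 to C9–C10 and replaces 1,5-induction by 1,3-induction.
- Ozonolysis of 4 with a deficit of O3 (PPh3 work-up, 4 recycled) gives 2-[(4R,6S)-2,2-dimethyl-6-(prop-2-en-1-yl)-1,3-dioxan-4-yl]acetaldehyde F2.
- Commercial 2-undecanone is converted with LiN(iPr)2 and Me3SiCl (THF, −78 °C) into trimethyl(undec-1-en-2-yloxy)silane F3.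
- BF3·OEt2-promoted Mukaiyama aldol of F3 with F2 (CH2Cl2, −78 °C) sets C9 1,3-anti to C7 (polar Evans model). It gives (2S)-1-[(4S,6S)-2,2-dimethyl-6-(prop-2-en-1-yl)-1,3-dioxan-4-yl]-2-hydroxytridecan-4-one F4.
- Narasaka–Prasad reduction (Et2BOMe, NaBH4, THF/MeOH, −78 °C) sets C11 syn to C9 and gives 9.

Step 3. The risk is that oxidising one of two identical alkenes is statistical: about 45% of 5 per pass at best, plus diketone and some acetonide loss. The fallback runs from 2 back to 5. It gives up two-directional growth and builds the two ends differently from the start.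
- Commercial 2-(2-methyl-1,3-dioxolan-2-yl)ethanol, which carries C7–C10 with the ketone masked, is allylated with 2 under the step 1 conditions but with the (R)-ligand. This gives (2R)-1-(2-methyl-1,3-dioxolan-2-yl)pent-4-en-2-ol F5.
- Ozonolysis with NaBH4 work-up gives (3R)-4-(2-methyl-1,3-dioxolan-2-yl)butane-1,3-diol F6.
- A second iridium-catalysed allylation with 2 and the (S)-ligand takes place only at the primary alcohol of the unprotected 1,3-diol. It sets C5 anti under catalyst control and gives (2R,4S)-1-(2-methyl-1,3-dioxolan-2-yl)hept-6-ene-2,4-diol F7.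
- PPTS in acetone exchanges the acetals (dioxolane off, acetonide on) and gives 5.

**Further compounds**
F1 | step 7 | methyl (2Z)-4-[(4S,6S)-6-[(2R,4R)-2,4-dihydroxytridecyl]-2,2-dimethyl-1,3-dioxan-4-yl]but-2-enoate | CCCCCCCCC[C@@H](O)C[C@@H](O)C[C@H]1C[C@@H](OC(C)(C)O1)C/C=C\C(=O)OC
F2 | step 4 | 2-[(4R,6S)-2,2-dimethyl-6-(prop-2-en-1-yl)-1,3-dioxan-4-yl]acetaldehyde | O=CC[C@H]1C[C@@H](OC(C)(C)O1)CC=C
F3 | step 4 | trimethyl(undec-1-en-2-yloxy)silane | C=C(CCCCCCCCC)O[Si](C)(C)C
F4 | step 4 | (2S)-1-[(4S,6S)-2,2-dimethyl-6-(prop-2-en-1-yl)-1,3-dioxan-4-yl]-2-hydroxytridecan-4-one | CCCCCCCCCC(=O)C[C@@H](O)C[C@H]1C[C@@H](OC(C)(C)O1)CC=C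
F5 | step 3 | (2R)-1-(2-methyl-1,3-dioxolan-2-yl)pent-4-en-2-ol | CC1(OCCO1)C[C@H](O)CC=C
F6 | step 3 | (3R)-4-(2-methyl-1,3-dioxolan-2-yl)butane-1,3-diol | CC1(OCCO1)C[C@H](O)CCO
F7 | step 3 | (2R,4S)-1-(2-methyl-1,3-dioxolan-2-yl)hept-6-ene-2,4-diol | CC1(OCCO1)C[C@H](O)C[C@@H](O)CC=C
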